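## Retrosynthetic overview

1. Target ⇐ hydrolysis of two acetonides ⇐ electrophilic C5 chlorination (NCS) of the 6H-isochromen-6-one core.
2. Ring B (carbocycle) ⇐ intramolecular aldol condensation of a C6 methyl ketone onto the C4a carbonyl of a 4-pyranone. Ring A (pyran) is bought as kojic acid, so ring A comes first and ring B closes last.
3. C1'=C2' (E) ⇐ Horner–Wadsworth–Emmons union of a pyranylmethylphosphonate with an α-quaternary aldehyde from L-isoleucine (C4', C5' from the pool; C3' by chelation-controlled MeMgBr addition).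
4. cis-7,8-Diol ⇐ syn-dihydroxylation of a (Z)-alkenylpyranone steered by a removable C6 carbinol centre; C8–C8a ⇐ Suzuki coupling of a kojic triflate with a (Z)-alkenylboronate from (S)-but-3-yn-2-ol.
5. Three branches (boronate, pyranone, aldehyde) converge; 21 steps in total, 12 in the longest line.

Numbering used throughout, also for precursors: isochromene locants for the core (C1, O2, C3, C4, C4a, C5–C8, C8a) and primed locants for the side chain. The SMILES is read as (7R,8R) with a cis-7,8-diol and (1'E,3'R,4'S,5'S).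

## Route

**Step 1**
Reactants: 1 (S)-but-3-yn-2-ol
Product: 3 (2S,3Z)-4-iodo-3-methylbut-3-en-2-ol, via alkenylmagnesium alkoxide 2 (not isolated)
Conditions: MeMgBr (3 equiv), copper monoiodide (CuI, 10 mol %), THF, 0 °C → rt; then I2, −20 → 0 °C; aq. NH4Cl
Reagents that add atoms: methylmagnesium bromide (C[Mg]Br); iodine (II)
Why: Copper-catalysed anti-carbomagnesiation of the propargylic alkoxide (Duboudin–Jousseaume reaction) puts methyl on the internal alkyne carbon and the alkoxide-chelated magnesium on the terminal carbon, so iodinolysis gives the (Z)-iodide with retention and the carbinol centre is untouched.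

**Step 2**
Reactants: 3 (2S,3Z)-4-iodo-3-methylbut-3-en-2-ol
Product: 4 TBS ether of 3
Conditions: TBSCl, imidazole, DMF, rt
Reagents that add atoms: tert-butyldimethylsilyl chloride (CC(C)(C)[Si](C)(C)Cl)
Why: Imidazole-promoted silylation of the secondary alcohol gives the bulky, non-coordinating ether that later steers the osmylation and keeps the C6 oxygen out of the acetonide.

**Step 3**
Reactants: 4 TBS ether of 3
Product: 5 (Z)-alkenyl pinacol boronate
Conditions: B2pin2, PdCl2(PPh3)2 (3 mol %), PPh3 (6 mol %), KOPh, toluene, 50 °C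
Reagents that add atoms: bis(pinacolato)diboron (CC1(C)OB(OC1(C)C)B1OC(C)(C)C(C)(C)O1)
Why: Miyaura borylation of the alkenyl iodide with the mild base KOPh proceeds with retention of the Z geometry and tolerates the silyl ether.

**Step 4**
Reactants: 6 kojic acid
Product: 7 chlorokojic acid
Conditions: SOCl2 (neat), rt
Reagents that add atoms: thionyl chloride (ClS(Cl)=O)
Why: Deoxychlorination of the primary alcohol through its chlorosulfite leaves the acidic enolic 5-OH unchanged.

**Step 5**
Reactants: 7 chlorokojic acid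
Product: 8 6-(chloromethyl)-4-oxo-4H-pyran-3-yl triflate
Conditions: Tf2O, 2,6-lutidine, CH2Cl2, −20 → 0 °C
Reagents that add atoms: trifluoromethanesulfonic anhydride (O=S(=O)(OS(=O)(=O)C(F)(F)F)C(F)(F)F)
Why: O-Sulfonylation of the phenol-like hydroxyl installs the cross-coupling handle at the future C8a, and the hindered base avoids quaternisation by the chloromethyl group.

**Step 6**
Reactants: 8 chloromethyl pyranone triflate
Product: 9 diethyl pyranylmethylphosphonate triflate
Conditions: P(OEt)3, NaI (cat.), toluene, 100 °C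
Reagents that add atoms: triethyl phosphite (CCOP(OCC)OCC)
Why: Michaelis–Arbuzov reaction of the activated pyranylmethyl chloride, while the sp2 C–OTf bond is inert to the phosphite in the absence of a transition-metal catalyst.

**Step 7**
Reactants: 9 phosphonate triflate; 5 (Z)-alkenyl pinacol boronate
Product: 10 5-[(1Z,3S)-3-silyloxy-2-methylbut-1-enyl]pyranone phosphonate
Conditions: Pd(PPh3)4 (5 mol %), K3PO4, 1,4-dioxane/H2O (10:1), 70 °C
Reagents that add atoms: none
Why: Suzuki–Miyaura coupling of the electron-poor triflate forms the C8–C8a bond with retention of alkene geometry, placing the pyranone cis to the carbinol carbon.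

**Step 8**
Reactants: 10 (Z)-alkenylpyranone
Product: 11 (7R,8R)-diol (1R,2R,3S in the butyl chain)
Conditions: OsO4 (5 mol %), NMO, acetone/H2O (5:1), 0 °C → rt
Reagents that add atoms: osmium tetroxide (O=[Os](=O)(=O)=O); N-methylmorpholine N-oxide (C[N+]1([O-])CCOCC1); water (O)
Why: Upjohn dihydroxylation is syn and, because A(1,3) strain in the Z-trisubstituted allylic ether holds the allylic C–H in the alkene plane, OsO4 adds anti to the silyloxy group (Kishi's empirical rule), so the (S)-carbinol sets 7R and 8R while the push–pull pyranone double bonds are too electron-poor to compete.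

**Step 9**
Reactants: 11 diol
Product: 12 7,8-acetonide phosphonate
Conditions: Me2C(OMe)2, PPTS (cat.), CH2Cl2, rt
Reagents that add atoms: 2,2-dimethoxypropane (COC(C)(C)OC)
Why: Acid-catalysed transketalisation closes the dioxolane on the only free 1,2-diol and holds the pyranone and the future acetyl group cis for the later ring closure.

**Step 10**
Reactants: 13 L-isoleucine
Product: 14 (2S,3S)-2-hydroxy-3-methylpentanoic acid
Conditions: NaNO2, 1 M H2SO4, 0 °C → rt
Reagents that add atoms: water (O)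
Why: Diazotisation with neighbouring-carboxylate participation (double inversion) replaces NH2 by OH with net retention, so both stereocentres of the amino acid become C4' and C5'.

**Step 11**
Reactants: 14 hydroxy acid
Product: 15 (2S,3S)-2-hydroxy Weinreb amide
Conditions: MeNH(OMe)·HCl, EDC·HCl, HOBt, iPr2NEt, CH2Cl2, 0 °C → rt
Reagents that add atoms: N,O-dimethylhydroxylamine hydrochloride (CNOC.Cl)
Why: Carbodiimide/HOBt amide coupling, in which the amine outcompetes the hindered secondary hydroxyl for the active ester so no O-protection is needed.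

**Step 12**
Reactants: 15 Weinreb amide
Product: 16 (5S,6S)-5-hydroxy-2,6-dimethyloct-2-en-4-one
Conditions: Me2C=CHMgBr (3 equiv), THF, −20 → 0 °C; inverse quench into cold aq. NH4Cl
Reagents that add atoms: 2-methylprop-1-enylmagnesium bromide (CC(C)=C[Mg]Br)
Why: Weinreb ketone synthesis in which the first equivalent forms the magnesium alkoxide and the chelated tetrahedral intermediate blocks over-addition and epimerisation, the β,β-dimethyl enone resisting conjugate addition on work-up.

**Step 13**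
Reactants: 16 α-hydroxy enone
Product: 17 (4R,5S,6S)-2,4,6-trimethyloct-2-ene-4,5-diol
Conditions: MeMgBr (3 equiv), THF, −78 → −40 °C; aq. NH4Cl
Reagents that add atoms: methylmagnesium bromide (C[Mg]Br)
Why: Chelation-controlled 1,2-addition (Cram cyclic model): the magnesium alkoxide bridges to the ketone oxygen and methyl enters from the side of the α-hydrogen, anti to the sec-butyl group, setting the tertiary carbinol (future C3', R) anti to the C4' hydroxyl.

**Step 14**
Reactants: 17 diol
Product: 18 side-chain acetonide with isobutenyl group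
Conditions: 2-methoxypropene, PPTS (cat.), CH2Cl2, 0 °C
Reagents that add atoms: 2-methoxypropene (COC(C)=C)
Why: Mild PPTS-catalysed ketalisation protects the tertiary/secondary 1,2-diol without ionising the tertiary allylic alcohol.

**Step 15**
Reactants: 18 isobutenyl acetonide
Product: 20 (4S,5S)-5-[(2S)-butan-2-yl]-2,2,4-trimethyl-1,3-dioxolane-4-carbaldehyde, via ozonide 19 (not isolated)
Conditions: O3, CH2Cl2, −78 °C; then Me2S, −78 °C → rt
Reagents that add atoms: ozone ([O-][O+]=O)
Why: Ozonolysis with reductive work-up cleaves the trisubstituted alkene and unmasks the non-enolisable α-quaternary aldehyde (future C2').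

**Step 16**
Reactants: 12 acetonide phosphonate; 20 side-chain aldehyde
Product: 21 (E)-alkenyl pyranone bis-acetonide silyl ether
Conditions: LiN(SiMe3)2 (1.05 equiv), THF, −78 °C; then 20, −78 °C → rt
Reagents that add atoms: none
Why: Horner–Wadsworth–Emmons olefination in which the carbanion, stabilised through the pyranone as a vinylogous β-keto phosphonate, adds to the non-enolisable aldehyde and the equilibrated adduct eliminates to the conjugated (E)-alkene.

**Step 17**
Reactants: 21 silyl ether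
Product: 22 secondary alcohol
Conditions: HF·pyridine, pyridine, THF, 0 °C → rt
Reagents that add atoms: none
Why: Buffered fluoride cleavage of the secondary silyl ether leaves both acetonides and the dienyl pyranone untouched.

**Step 18**
Reactants: 22 secondary alcohol
Product: 23 methyl ketone
Conditions: Dess–Martin periodinane, pyridine, CH2Cl2, 0 °C → rt
Reagents that add atoms: none
Why: Dess–Martin oxidation under near-neutral conditions gives the C6 methyl ketone and removes the auxiliary C6 stereocentre without touching the quaternary C7.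

**Step 19 (key ring closure)**
Reactants: 23 methyl ketone
Product: 26 5-deschloro isochromenone bis-acetonide, via lithium enolate 24 (not isolated), via lithium aldolate 25 (not isolated)
Conditions: LiN(SiMe3)2 (1.2 equiv), THF, −78 → −40 °C; then CF3CO2H (3 equiv), −78 → 0 °C; aq. NaHCO3
Reagents that add atoms: none
Why: Intramolecular aldol condensation in which the kinetic lithium enolate of the only enolisable position adds 1,2 to the vinylogous-ester carbonyl C4a in a 6-exo closure favoured by the cis-dioxolane (hard-enolate addition as in a Stork–Danheiser sequence), and acid then ionises the bis-allylic carbinol to a pyrylium ion that loses H5 to give the 6H-isochromen-6-one, with C7 and C8 unaffected.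

**Step 20**
Reactants: 26 5-deschloro isochromenone
Product: 27 5-chloro isochromenone bis-acetonide
Conditions: NCS (1.05 equiv), MeCN, 0 °C → rt, dark
Reagents that add atoms: N-chlorosuccinimide (ClN1C(=O)CCC1=O)
Why: Electrophilic chlorination at C5, the nucleophilic exocyclic carbon of the 4-alkylidenepyran (α-carbon of a doubly vinylogous ester), passes through a pyrylium σ-complex that re-forms the chromophore by loss of H5.

**Step 21**
Reactants: 27 5-chloro bis-acetonide
Product: 28 target compound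
Conditions: CF3CO2H/H2O/THF (2:1:2), 0 °C → rt; NaHCO3 quench
Reagents that add atoms: none
Why: Acid-catalysed hydrolysis of both isopropylidene ketals by C–O cleavage at the ketal carbons frees the four hydroxyls without breaking a bond to any stereocentre.

## Compound list

1 | (S)-but-3-yn-2-ol | C[C@H](O)C#C | starting material
2 | bromomagnesium (2S,3Z)-4-(bromomagnesio)-3-methylbut-3-en-2-olate | C[C@H](O[Mg]Br)/C(C)=C\[Mg]Br | intermediate (not isolated)
3 | (2S,3Z)-4-iodo-3-methylbut-3-en-2-ol | C[C@H](O)/C(C)=C\I | intermediate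
4 | tert-butyl{[(2S,3Z)-4-iodo-3-methylbut-3-en-2-yl]oxy}dimethylsilane | C[C@H](O[Si](C)(C)C(C)(C)C)/C(C)=C\I | intermediate
5 | tert-butyldimethyl{[(2S,3Z)-3-methyl-4-(4,4,5,5-tetramethyl-1,3,2-dioxaborolan-2-yl)but-3-en-2-yl]oxy}silane | C[C@H](O[Si](C)(C)C(C)(C)C)/C(C)=C\B1OC(C)(C)C(C)(C)O1 | intermediate
6 | kojic acid, 5-hydroxy-2-(hydroxymethyl)-4H-pyran-4-one | OCC1=CC(=O)C(O)=CO1 | starting material
7 | chlorokojic acid, 2-(chloromethyl)-5-hydroxy-4H-pyran-4-one | ClCC1=CC(=O)C(O)=CO1 | intermediate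
8 | 6-(chloromethyl)-4-oxo-4H-pyran-3-yl trifluoromethanesulfonate | ClCC1=CC(=O)C(OS(=O)(=O)C(F)(F)F)=CO1 | intermediate
9 | diethyl ({4-oxo-5-[(trifluoromethanesulfonyl)oxy]-4H-pyran-2-yl}methyl)phosphonate | CCOP(=O)(OCC)CC1=CC(=O)C(OS(=O)(=O)C(F)(F)F)=CO1 | intermediate
10 | diethyl ({5-[(1Z,3S)-3-{[tert-butyl(dimethyl)silyl]oxy}-2-methylbut-1-en-1-yl]-4-oxo-4H-pyran-2-yl}methyl)phosphonate | C[C@H](O[Si](C)(C)C(C)(C)C)/C(C)=C\C1=COC(CP(=O)(OCC)OCC)=CC1=O | intermediate
11 | diethyl ({5-[(1R,2R,3S)-3-{[tert-butyl(dimethyl)silyl]oxy}-1,2-dihydroxy-2-methylbutyl]-4-oxo-4H-pyran-2-yl}methyl)phosphonate | C[C@H](O[Si](C)(C)C(C)(C)C)[C@](C)(O)[C@H](O)C1=COC(CP(=O)(OCC)OCC)=CC1=O | intermediate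
12 | diethyl ({5-[(4R,5R)-5-[(1S)-1-{[tert-butyl(dimethyl)silyl]oxy}ethyl]-2,2,5-trimethyl-1,3-dioxolan-4-yl]-4-oxo-4H-pyran-2-yl}methyl)phosphonate | C[C@H](O[Si](C)(C)C(C)(C)C)[C@]1(C)OC(C)(C)O[C@@H]1C2=COC(CP(=O)(OCC)OCC)=CC2=O | intermediate
13 | L-isoleucine, (2S,3S)-2-amino-3-methylpentanoic acid | CC[C@H](C)[C@H](N)C(=O)O | starting material
14 | (2S,3S)-2-hydroxy-3-methylpentanoic acid | CC[C@H](C)[C@H](O)C(=O)O | intermediate
15 | (2S,3S)-2-hydroxy-N-methoxy-N,3-dimethylpentanamide | CC[C@H](C)[C@H](O)C(=O)N(C)OC | intermediate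
16 | (5S,6S)-5-hydroxy-2,6-dimethyloct-2-en-4-one | CC[C@H](C)[C@H](O)C(=O)C=C(C)C | intermediate
17 | (4R,5S,6S)-2,4,6-trimethyloct-2-ene-4,5-diol | CC[C@H](C)[C@H](O)[C@](C)(O)C=C(C)C | intermediate
18 | (4R,5S)-5-[(2S)-butan-2-yl]-2,2,4-trimethyl-4-(2-methylprop-1-en-1-yl)-1,3-dioxolane | CC[C@H](C)[C@@H]1OC(C)(C)O[C@]1(C)C=C(C)C | intermediate
19 | 3-{(4S,5S)-5-[(2S)-butan-2-yl]-2,2,4-trimethyl-1,3-dioxolan-4-yl}-5,5-dimethyl-1,2,4-trioxolane (ozonide; trioxolane C3 configuration not defined) | CC[C@H](C)[C@@H]1OC(C)(C)O[C@]1(C)C2OOC(C)(C)O2 | intermediate (not isolated)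
20 | (4S,5S)-5-[(2S)-butan-2-yl]-2,2,4-trimethyl-1,3-dioxolane-4-carbaldehyde | CC[C@H](C)[C@@H]1OC(C)(C)O[C@]1(C)C=O | intermediate
21 | 2-{(E)-2-[(4R,5S)-5-[(2S)-butan-2-yl]-2,2,4-trimethyl-1,3-dioxolan-4-yl]ethenyl}-5-{(4R,5R)-5-[(1S)-1-{[tert-butyl(dimethyl)silyl]oxy}ethyl]-2,2,5-trimethyl-1,3-dioxolan-4-yl}-4H-pyran-4-one | CC[C@H](C)[C@@H]1OC(C)(C)O[C@]1(C)/C=C/C2=CC(=O)C(=CO2)[C@H]3OC(C)(C)O[C@@]3(C)[C@H](C)O[Si](C)(C)C(C)(C)C | intermediate
22 | 2-{(E)-2-[(4R,5S)-5-[(2S)-butan-2-yl]-2,2,4-trimethyl-1,3-dioxolan-4-yl]ethenyl}-5-{(4R,5S)-5-[(1S)-1-hydroxyethyl]-2,2,5-trimethyl-1,3-dioxolan-4-yl}-4H-pyran-4-one (same spatial arrangement as 21; the descriptor change at ring position 5 is a priority effect) | CC[C@H](C)[C@@H]1OC(C)(C)O[C@]1(C)/C=C/C2=CC(=O)C(=CO2)[C@H]3OC(C)(C)O[C@@]3(C)[C@H](C)O | intermediate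
23 | 5-[(4R,5R)-5-acetyl-2,2,5-trimethyl-1,3-dioxolan-4-yl]-2-{(E)-2-[(4R,5S)-5-[(2S)-butan-2-yl]-2,2,4-trimethyl-1,3-dioxolan-4-yl]ethenyl}-4H-pyran-4-one | CC[C@H](C)[C@@H]1OC(C)(C)O[C@]1(C)/C=C/C2=CC(=O)C(=CO2)[C@H]3OC(C)(C)O[C@@]3(C)C(C)=O | intermediate
24 | lithium enolate of 23 (1-lithiooxyethenyl group in place of acetyl) | CC[C@H](C)[C@@H]1OC(C)(C)O[C@]1(C)/C=C/C2=CC(=O)C(=CO2)[C@H]3OC(C)(C)O[C@@]3(C)C(=C)O[Li] | intermediate (not isolated)
25 | lithium aldolate: 4a-lithiooxy-4a,5-dihydro precursor of 26 (C4a configuration not defined, lost on dehydration) | CC[C@H](C)[C@@H]1OC(C)(C)O[C@]1(C)/C=C/C2=CC3(O[Li])CC(=O)[C@]4(C)OC(C)(C)O[C@@H]4C3=CO2 | intermediate (not isolated)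
26 | (7R,8R)-3-{(E)-2-[(4R,5S)-5-[(2S)-butan-2-yl]-2,2,4-trimethyl-1,3-dioxolan-4-yl]ethenyl}-7,8-(isopropylidenedioxy)-7-methyl-7,8-dihydro-6H-isochromen-6-one | CC[C@H](C)[C@@H]1OC(C)(C)O[C@]1(C)/C=C/C2=CC3=CC(=O)[C@]4(C)OC(C)(C)O[C@@H]4C3=CO2 | intermediate
27 | (7R,8R)-3-{(E)-2-[(4R,5S)-5-[(2S)-butan-2-yl]-2,2,4-trimethyl-1,3-dioxolan-4-yl]ethenyl}-5-chloro-7,8-(isopropylidenedioxy)-7-methyl-7,8-dihydro-6H-isochromen-6-one | CC[C@H](C)[C@@H]1OC(C)(C)O[C@]1(C)/C=C/C2=CC3=C(Cl)C(=O)[C@]4(C)OC(C)(C)O[C@@H]4C3=CO2 | intermediate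
28 | (7R,8R)-5-chloro-3-[(1E,3R,4S,5S)-3,4-dihydroxy-3,5-dimethylhept-1-en-1-yl]-7,8-dihydroxy-7-methyl-7,8-dihydro-6H-isochromen-6-one | CC[C@H](C)[C@H](O)[C@](C)(O)/C=C/C1=CC2=C(Cl)C(=O)[C@](C)(O)[C@H](O)C2=CO1 | target

## Step count and risks

Total: 21 steps. Longest linear sequence: 12 steps (for example 6 → 28 through steps 4–9 and 16–21; the lines from 1 and from 13 are equally long).

**Step 19 (aldol ring closure).** The enolate could instead add in conjugate fashion at C1, or the aldolate could revert before dehydration. The fallback sets out from 23 and comes back at 26. The kinetic enolate is trapped by internal quench (LiN(SiMe3)2, Me3SiCl, THF, −78 °C) as the trimethylsilyl enol ether F1. MeOTf with 2,6-di-tert-butylpyridine in CH2Cl2 at 0 °C then methylates the pyranone oxygen to the 4-methoxypyrylium triflate F2, which is not isolated. In F2, C4a is an ipso-electrophile; a Mukaiyama-type attack of the tethered enol silane followed by loss of methanol gives 26.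

**Step 21 (final acetonide hydrolysis).** Aqueous acid could ionise the C8 or C3' allylic C–O bonds of the finished chromophore. The fallback sets out from 23 and comes back at 28. Both acetonides are hydrolysed at the acid-stable pyranone stage (2 M HCl, THF, rt) to the tetraol ketone F3. Persilylation (Me3SiCl, imidazole, DMF) gives the tetrakis(trimethylsilyl) ether F4. Ring closure as in step 19, followed by methanolysis of the silyl ethers (citric acid, MeOH, 0 °C), gives the 5-deschloro tetraol F5. NCS chlorination as in step 20 then gives 28, so no strong acid is used once the chromophore exists.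

**Step 7 (Suzuki coupling).** The hindered (Z)-boronate may protodeboronate, and the triflate and pyranone are base-sensitive. The fallback sets out from 4 and comes back at 10. Lithium–iodine exchange (t-BuLi, Et2O, −78 °C) and quench with Bu3SnCl give the (Z)-alkenylstannane F6. Stille coupling of F6 with triflate 9 (Pd(PPh3)4, copper monoiodide, LiCl, DMF, 50 °C) gives 10 without base or water.

## Further compounds

F1 | step 19 | trimethylsilyl enol ether of 23 (1-[(trimethylsilyl)oxy]ethenyl in place of acetyl) | CC[C@H](C)[C@@H]1OC(C)(C)O[C@]1(C)/C=C/C2=CC(=O)C(=CO2)[C@H]3OC(C)(C)O[C@@]3(C)C(=C)O[Si](C)(C)C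
F2 | step 19 | 4-methoxypyrylium trifluoromethanesulfonate formed by O-methylation of F1 | CC[C@H](C)[C@@H]1OC(C)(C)O[C@]1(C)/C=C/c2cc(OC)c(c[o+]2)[C@H]3OC(C)(C)O[C@@]3(C)C(=C)O[Si](C)(C)C.[O-]S(=O)(=O)C(F)(F)F
F3 | step 21 | 5-[(1R,2R)-1,2-dihydroxy-2-methyl-3-oxobutyl]-2-[(1E,3R,4S,5S)-3,4-dihydroxy-3,5-dimethylhept-1-en-1-yl]-4H-pyran-4-one | CC[C@H](C)[C@H](O)[C@](C)(O)/C=C/C1=CC(=O)C(=CO1)[C@@H](O)[C@@](C)(O)C(C)=O
F4 | step 21 | tetrakis(trimethylsilyl) ether of F3 | CC[C@H](C)[C@H](O[Si](C)(C)C)[C@](C)(O[Si](C)(C)C)/C=C/C1=CC(=O)C(=CO1)[C@@H](O[Si](C)(C)C)[C@@](C)(O[Si](C)(C)C)C(C)=O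
F5 | step 21 | (7R,8R)-3-[(1E,3R,4S,5S)-3,4-dihydroxy-3,5-dimethylhept-1-en-1-yl]-7,8-dihydroxy-7-methyl-7,8-dihydro-6H-isochromen-6-one | CC[C@H](C)[C@H](O)[C@](C)(O)/C=C/C1=CC2=CC(=O)[C@](C)(O)[C@H](O)C2=CO1
F6 | step 7 | tert-butyldimethyl{[(2S,3Z)-3-methyl-4-(tributylstannyl)but-3-en-2-yl]oxy}silane | C[C@H](O[Si](C)(C)C(C)(C)C)/C(C)=C\[Sn](CCCC)(CCCC)CCCC
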